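**Plan**

1. Numbering used (same in both halves): ring A = C1–C5 and C10 (two methyls on C4, one on C10); ring B = C5–C10 (methyl on C8, double bond C8=C9); C11 is the CH2 on C9, and the halves are joined C11–C11'.
2. Retrosynthesis: each C7 methylene is taken back to a carbonyl and each C5–H to a C5=C6 double bond; the central C11–C11' bond is then cut to two identical C15 dienones; in each dienone the ring B bonds C9–C10 and C5–C6 are cut, leaving 2,2,6-trimethylcyclohexanone (ring A) and 3-methylpenta-3,4-dien-2-one (C6–C9 with C11 and the C8 methyl).
3. Forward: ring A is bought; ring B is closed onto it in one flask by enol Michael addition (C10 to the central allene carbon C9) and aldol condensation (C6 onto C5); two molecules of the dienone are joined at C11 by oxidative coupling of the dienolate; hydrogenation of C5=C6 and removal of the C7 carbonyls finish the route.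
4. Enabling feature: C10 and C5 are the α-carbon and the carbonyl carbon of a ketone whose other α-carbon, C4, is quaternary, so ring A has one enol only and, once C10 is quaternary, a carbonyl that cannot enolise; the temporary C7 carbonyl then leaves the C11 methyl as the only acidic position of the dienone.
5. Stereochemistry: C10 is set by a chiral phosphoric acid in the Michael step; C5 by hydrogenation from the face opposite to the C10 methyl and the axial C4 methyl (trans fusion); coupling two enantioenriched halves gives the C2-symmetric isomer, and the meso isomer that the minor enantiomer would give is separable.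

Key step: step 3

Assumption: the phosphoric acid enantiomer in step 3 is the one that delivers the (R)-configured quaternary carbon of 9; a test run will show which one that is.

**Route**

Step 1
Reactants: 1 1-bromobut-2-yne; 2 acetaldehyde
Product: 4 3-methylpenta-3,4-dien-2-ol (racemic), via but-2-ynylindium dibromide 3 (not isolated)
Conditions: In powder, THF, rt (Barbier conditions); aq. NH4Cl work-up
Reagents that add atoms: none
Why: Barbier-type indium-mediated carbonyl addition in which the methyl-substituted propargylindium species 3 reacts through its remote alkyne carbon (SE2') and so should give the α-allenic alcohol and not the homopropargylic isomer; the carbinol stereocentre forms racemic and is destroyed in step 2.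

Step 2
Reactants: 4 3-methylpenta-3,4-dien-2-ol
Product: 5 3-methylpenta-3,4-dien-2-one
Conditions: Dess–Martin periodinane, CH2Cl2, 0 °C; kept as a cold solution and used at once
Reagents that add atoms: none
Why: Dess–Martin oxidation of a secondary α-allenic alcohol to the allenyl ketone under neutral, metal-free conditions that should leave the cumulated diene intact; no stereocentre remains.

Step 3
Reactants: 6 2,2,6-trimethylcyclohexan-1-one (racemic); 5 3-methylpenta-3,4-dien-2-one
Product: 9 (4aR)-3,4,4a,8,8-pentamethyl-5,6,7,8-tetrahydronaphthalen-2(4aH)-one, via Michael adduct 7 (not isolated), via ketol 8 (not isolated)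
Conditions: 3,3'-bis(2,4,6-triisopropylphenyl)-1,1'-binaphthyl-2,2'-diyl hydrogen phosphate (TRIP, 10 mol%, enantiomer chosen for (4aR)-9), cyclohexane, 50 °C, slow addition of 5 to 6 (2 equiv); then KOH (powdered), xylenes, reflux, Dean–Stark, same flask
Reagents that add atoms: none
Why: Proposed new method: the chiral phosphoric acid is expected to turn 6 into its only possible enol (C4 is quaternary, so enolisation can go only toward C10) and, hydrogen-bonded to the enol OH and to the carbonyl of 5, to guide C10 onto the sp-hybridised central carbon C9 of the allenyl ketone, an unhindered electrophilic carbon that can accept a fully substituted nucleophile, after which tautomerisation gives 7. The closest known reaction type is the Brønsted acid (enol) catalysed Michael addition of α-branched cyclic ketones to vinyl ketones, and the closest known ring construction is the Robinson annulation with alkynyl ketones that ends in cross-conjugated dienones. After the switch to KOH the methyl ketone enolate carbon C6 adds to the ring A carbonyl C5 in a 6-(enolendo)-exo-trig aldol closure, and E1cB loss of water from ketol 8 completes ring B. The only new stereocentre that survives, C10 (C4a, R), is set in the Michael step by the catalyst, the racemic stereocentre of 6 being erased in the enol. The step needs regiocontrol in both partners: 6 has no second enolisable position and, once C10 is quaternary, its carbonyl has no α-hydrogen and can act only as the aldol acceptor, while of the nucleophilic carbons that base can generate in the side chain (C6, C8, C11) only C6 can reach C5 through a six-membered ring, the Z and E forms of 7 interconverting through the dienolate. The Michael addition is not expected to reverse under the basic second stage, because that would regenerate the allene.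

Step 4
Reactants: 9 (4aR)-3,4,4a,8,8-pentamethyl-5,6,7,8-tetrahydronaphthalen-2(4aH)-one (two molecules per molecule of product)
Product: 11 4,4'-(ethane-1,2-diyl)bis[(4aR)-3,4a,8,8-tetramethyl-5,6,7,8-tetrahydronaphthalen-2(4aH)-one], via lithium dienolate 10 (not isolated)
Conditions: LiN(iPr)2, THF, −78 to −40 °C; then anhydrous CuCl2, DMF, −78 °C to rt
Reagents that add atoms: second molecule of dienone 9, CC1=C(C)C(=O)C=C2C(C)(C)CCC[C@]12C
Why: Oxidative homocoupling of an enolate (one-electron oxidation by CuCl2 and radical dimerisation, a union of two nucleophilic carbons), in which each of the two molecules of 9 can be deprotonated only at the C11 methyl to give 10 and the new C11–C11' bond should form between the primary termini of two such radicals because the other radical terminus, C8, is fully substituted; no stereocentre is formed, so two (R)-halves can give only the (R,R)-dimer.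

Step 5
Reactants: 11 4,4'-(ethane-1,2-diyl)bis[(4aR)-3,4a,8,8-tetramethyl-5,6,7,8-tetrahydronaphthalen-2(4aH)-one]
Product: 12 4,4'-(ethane-1,2-diyl)bis[(4aS,8aS)-3,4a,8,8-tetramethyl-4a,5,6,7,8,8a-hexahydronaphthalen-2(1H)-one]
Conditions: H2 (3 atm), 10% Pd/C, EtOAc, rt
Reagents that add atoms: none
Why: Heterogeneous catalytic hydrogenation of the two trisubstituted enone double bonds C5=C6, the tetrasubstituted C8=C9 bonds being too hindered to adsorb, with hydrogen expected to reach C5 from the face opposite to the C10 methyl and the axial C4 methyl (as in the hydrogenation of 4,4,10-trimethyl-Δ5-octalins), which sets both C5 stereocentres as the trans ring fusion.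

Step 6
Reactants: 12 4,4'-(ethane-1,2-diyl)bis[(4aS,8aS)-3,4a,8,8-tetramethyl-4a,5,6,7,8,8a-hexahydronaphthalen-2(1H)-one]
Product: 13 bis(1,3-dithiolane) of 12 (each C7 carbonyl replaced by a spiro-1,3-dithiolane; 4aS,8aS in both halves)
Conditions: HSCH2CH2SH, BF3·OEt2 (cat.), CH2Cl2, 0 °C to rt
Reagents that add atoms: ethane-1,2-dithiol, SCCS
Why: Lewis acid catalysed dithioketalisation of the two enone carbonyls, with conjugate addition of the thiol blocked because C9 is fully substituted and the alkenes deactivated toward acid by conjugation; no stereocentre arises because each spiro carbon carries two identical sulfur arms.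

Step 7
Reactants: 13 bis(1,3-dithiolane) of 12
Product: 14 1,2-bis[(4aS,8aS)-2,5,5,8a-tetramethyl-3,4,4a,5,6,7,8,8a-octahydronaphthalen-1-yl]ethane (target)
Conditions: Raney Ni (W-2), EtOH, reflux
Reagents that add atoms: none
Why: Mozingo reduction (hydrogenolytic desulfurisation on Raney Ni) turns each dithioketal carbon into the C7 methylene without a carbocation, so the hindered tetrasubstituted C8=C9 bonds should stay in place and acid-triggered cyclisation between the two alkenes is avoided; no stereocentre is touched.

**Compound list**

1 | 1-bromobut-2-yne | CC#CCBr | starting material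
2 | acetaldehyde | CC=O | starting material
3 | but-2-yn-1-ylindium dibromide (propargylic form of the organoindium reagent) | CC#CC[In](Br)Br | intermediate
4 | 3-methylpenta-3,4-dien-2-ol (racemic) | CC(O)C(C)=C=C | intermediate
5 | 3-methylpenta-3,4-dien-2-one | CC(=O)C(C)=C=C | intermediate
6 | 2,2,6-trimethylcyclohexan-1-one (racemic) | CC1CCCC(C)(C)C1=O | starting material
7 | (R)-2,2,6-trimethyl-6-[(2Z)-3-methyl-4-oxopent-2-en-2-yl]cyclohexan-1-one (Z form shown; E and Z interconvert) | CC(=O)/C(C)=C(/C)[C@@]1(C)CCCC(C)(C)C1=O | intermediate
8 | (4aR)-8a-hydroxy-3,4,4a,8,8-pentamethyl-4a,5,6,7,8,8a-hexahydronaphthalen-2(1H)-one (carbinol configuration not defined, lost on dehydration) | CC1=C(C)C(=O)CC2(O)C(C)(C)CCC[C@]12C | intermediate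
9 | (4aR)-3,4,4a,8,8-pentamethyl-5,6,7,8-tetrahydronaphthalen-2(4aH)-one | CC1=C(C)C(=O)C=C2C(C)(C)CCC[C@]12C | intermediate
10 | lithium (4aR)-3,4a,8,8-tetramethyl-4-methylidene-4,4a,5,6,7,8-hexahydronaphthalen-2-olate | [Li+].[O-]C1=C(C)C(=C)[C@@]2(C)CCCC(C)(C)C2=C1 | intermediate
11 | 4,4'-(ethane-1,2-diyl)bis[(4aR)-3,4a,8,8-tetramethyl-5,6,7,8-tetrahydronaphthalen-2(4aH)-one] | CC1=C(CCC2=C(C)C(=O)C=C3C(C)(C)CCC[C@]23C)[C@@]2(C)CCCC(C)(C)C2=CC1=O | intermediate
12 | 4,4'-(ethane-1,2-diyl)bis[(4aS,8aS)-3,4a,8,8-tetramethyl-4a,5,6,7,8,8a-hexahydronaphthalen-2(1H)-one] | CC1=C(CCC2=C(C)C(=O)C[C@H]3C(C)(C)CCC[C@]23C)[C@@]2(C)CCCC(C)(C)[C@@H]2CC1=O | intermediate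
13 | bis(1,3-dithiolane) of 12 (spiro-dithiolane at each former carbonyl carbon; 4aS,8aS in both halves) | CC1=C(CCC2=C(C)C4(SCCS4)C[C@H]3C(C)(C)CCC[C@]23C)[C@@]2(C)CCCC(C)(C)[C@@H]2CC15SCCS5 | intermediate
14 | 1,2-bis[(4aS,8aS)-2,5,5,8a-tetramethyl-3,4,4a,5,6,7,8,8a-octahydronaphthalen-1-yl]ethane | CC1=C(CCC2=C(C)CC[C@H]3C(C)(C)CCC[C@]23C)[C@@]2(C)CCCC(C)(C)[C@@H]2CC1 | target

**Step count and risks**

Total step count: 7. Longest linear sequence: 7 steps (1 to 14 through steps 1–7; 5 steps from ketone 6).

Step 3 is the most likely to fail. The hindered ketone may enolise too slowly on the phosphoric acid, the catalyst may discriminate poorly between the two enol faces, or the allenyl ketone may oligomerise before it is captured. The fallback uses known chemistry and replaces catalyst control by resolution. It sets out from 6 and 5. LiN(iPr)2 in THF at −78 °C gives lithium 2,6,6-trimethylcyclohex-1-en-1-olate F1. This adds to the central allene carbon of 5 and gives, after aqueous work-up, racemic 2,2,6-trimethyl-6-(3-methyl-4-oxopent-2-en-2-yl)cyclohexan-1-one F2. KOH in refluxing xylenes with removal of water closes ring B through the racemic ketol 8a-hydroxy-3,4,4a,8,8-pentamethyl-4a,5,6,7,8,8a-hexahydronaphthalen-2(1H)-one F3 to racemic 3,4,4a,8,8-pentamethyl-5,6,7,8-tetrahydronaphthalen-2(4aH)-one F4. Preparative chromatography on a chiral stationary phase then gives 9, and (4aS)-3,4,4a,8,8-pentamethyl-5,6,7,8-tetrahydronaphthalen-2(4aH)-one F5 is set aside. The route is rejoined at 9.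

Step 4 is the second risk. The delocalised radical may couple through C8 or through oxygen instead of C11, or be oxidised further. The fallback sets out from 9. N-Bromosuccinimide with AIBN in refluxing PhCF3 should brominate the C11 methyl, whose radical is the only one conjugated with the carbonyl, to give (4aS)-4-(bromomethyl)-3,4a,8,8-tetramethyl-5,6,7,8-tetrahydronaphthalen-2(4aH)-one F6. Reductive homocoupling of two molecules of this allylic bromide with Ni(cod)2 (zerovalent nickel, DMF, rt) should then join the two primary allyl termini. The route is rejoined at 11.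

Step 5 is the third risk. Hydrogen may be delivered to the wrong face of C5=C6, which would give the cis ring fusion, or uptake at the hindered double bond may stall. The fallback sets out from 11 and replaces surface hydrogenation by electron transfer. Li in NH3/THF with t-BuOH (2 equiv per dienone) at −78 °C should reduce the enone arm that lacks the α-methyl group, and the carbanion at C5 should be protonated axially to the more stable trans fusion. This gives the dilithium bis(dienolate) of 12 F7, which an NH4Cl quench converts into 12. The route is rejoined at 12.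

**Further compounds**

F1 | step 3 | lithium 2,6,6-trimethylcyclohex-1-en-1-olate | [Li+].[O-]C1=C(C)CCCC1(C)C
F2 | step 3 | racemic 2,2,6-trimethyl-6-(3-methyl-4-oxopent-2-en-2-yl)cyclohexan-1-one | CC(=O)C(C)=C(C)C1(C)CCCC(C)(C)C1=O
F3 | step 3 | racemic 8a-hydroxy-3,4,4a,8,8-pentamethyl-4a,5,6,7,8,8a-hexahydronaphthalen-2(1H)-one | CC1=C(C)C(=O)CC2(O)C(C)(C)CCCC12C
F4 | step 3 | racemic 3,4,4a,8,8-pentamethyl-5,6,7,8-tetrahydronaphthalen-2(4aH)-one | CC1=C(C)C(=O)C=C2C(C)(C)CCCC12C
F5 | step 3 | (4aS)-3,4,4a,8,8-pentamethyl-5,6,7,8-tetrahydronaphthalen-2(4aH)-one | CC1=C(C)C(=O)C=C2C(C)(C)CCC[C@@]12C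
F6 | step 4 | (4aS)-4-(bromomethyl)-3,4a,8,8-tetramethyl-5,6,7,8-tetrahydronaphthalen-2(4aH)-one | BrCC1=C(C)C(=O)C=C2C(C)(C)CCC[C@]12C
F7 | step 5 | dilithium bis(dienolate) of 12 (C6=C7 enolate in each half; 4aS,8aS) | [Li+].[Li+].CC1=C(CCC2=C(C)C([O-])=C[C@H]3C(C)(C)CCC[C@]23C)[C@@]2(C)CCCC(C)(C)[C@@H]2C=C1[O-]
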